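**Strategy.** The route rests on cutting the bond between C1 of the furo[3,4-c]furan core (the α-oxy carbon between O2 and ring-fusion carbon C6a) and the ipso carbon of the prenyloxy aryl ring. The precursor is a bicyclic tetrahydrofuro[3,4-c]furan-1-carboxylic acid, assembled by a Cp2TiCl-mediated epoxide radical cyclisation, which carries only the silyl-protected guaiacyl ring. Dual photoredox/nickel decarboxylative arylation with the prenylated aryl bromide expels CO2, erases the C1 configuration through the O2-stabilised radical, and delivers the aryl group to the convex face of the cis-fused dioxabicyclo[3.3.0]octane, so that one operation joins both halves and sets the last stereocentre.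

Key step: step 8

Remark: the target is the (1S,3aR,4S,6aR) isomer; ethyl (E)-4-hydroxybut-2-enoate, 4-bromo-2-methoxyphenol and 1-bromo-3-methylbut-2-ene are taken as commercial. Ring A is the tetrahydrofuran holding C4, O5 and C6; ring B holds C1, O2 and C3.

**Step 1**
Reactants: 1 vanillin (4-hydroxy-3-methoxybenzaldehyde)
Product: 2 3-methoxy-4-(triisopropylsilyloxy)benzaldehyde
Conditions: iPr3SiCl, imidazole, DMF, 25 °C
Reagents that add atoms: chlorotriisopropylsilane, CC(C)[Si](Cl)(C(C)C)C(C)C
Why: Standard silylation of a phenol; the bulky aryl silyl ether should survive the Grignard reagent, trivalent titanium, cold hydroxide and the photocatalyst, and is removed last by fluoride.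

**Step 2**
Reactants: 2 3-methoxy-4-(triisopropylsilyloxy)benzaldehyde
Product: 3 rac-1-[3-methoxy-4-(triisopropylsilyloxy)phenyl]prop-2-en-1-ol
Conditions: CH2=CHMgBr, THF, −78 to 0 °C; aq. NH4Cl
Reagents that add atoms: vinylmagnesium bromide, C=C[Mg]Br
Why: Grignard 1,2-addition to the aldehyde; the carbinol is made racemic because its configuration is set in step 3.

**Step 3**
Reactants: 3 rac-1-[3-methoxy-4-(triisopropylsilyloxy)phenyl]prop-2-en-1-ol (2 equiv), 4 ethyl (E)-4-hydroxybut-2-enoate
Product: 5 ethyl (E)-4-{[(1S)-1-[3-methoxy-4-(triisopropylsilyloxy)phenyl]prop-2-en-1-yl]oxy}but-2-enoate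
Conditions: [Ir(cod)Cl]2 (3 mol %), BINOL-phosphoramidite ligand with a dibenzo[b,f]azepine olefin donor (12 mol %, enantiomer chosen for the (S)-ether), (PhO)2P(O)OH (5 mol %), ClCH2CH2Cl, 25 °C
Reagents that add atoms: none
Why: Enantioselective allylic etherification of a racemic branched allylic alcohol catalysed by [Ir(cod)Cl]2 and the chiral ligand: acid-assisted ionisation of 3 with loss of water gives an allyl fragment bound to iridium, the chiral ligand directs alcohol 4 to one face of the branched terminus (the matched enantiomer of 3 reacts faster and the rest is separated), and this sets the (S) centre that becomes C4.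

**Step 4**
Reactants: 5 ethyl (E)-4-{[(1S)-1-[3-methoxy-4-(triisopropylsilyloxy)phenyl]prop-2-en-1-yl]oxy}but-2-enoate
Product: 6 ethyl (E)-4-{(R)-[3-methoxy-4-(triisopropylsilyloxy)phenyl](oxiran-2-yl)methoxy}but-2-enoate, both oxirane epimers (same spatial arrangement at the benzylic carbon; the descriptor changes by priority only)
Conditions: mCPBA, NaHCO3, CH2Cl2, 0 to 25 °C
Reagents that add atoms: 3-chloroperoxybenzoic acid, OOC(=O)c1cccc(Cl)c1
Why: Prilezhaev epoxidation should be chemoselective for the isolated vinyl group because the enoate alkene is electron-poor; the new oxirane centre needs no control since it becomes a planar radical in step 5.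

**Step 5**
Reactants: 6 ethyl (E)-4-{(R)-[3-methoxy-4-(triisopropylsilyloxy)phenyl](oxiran-2-yl)methoxy}but-2-enoate
Product: 8 ethyl (3aR,4S,6aR)-4-[3-methoxy-4-(triisopropylsilyloxy)phenyl]tetrahydro-1H,3H-furo[3,4-c]furan-1-carboxylate as a mixture of C1 epimers, via iodo ester 7 (not isolated)
Conditions: Cp2TiCl (2.2 equiv, from Cp2TiCl2 and Zn in THF, decanted from Zn), slow addition of 6, THF, 25 °C; then I2 (1.2 equiv), 0 to 25 °C
Reagents that add atoms: none
Why: Proposed new method: Cp2TiCl opens the epoxide reductively to the β-titanoxy secondary radical, which adds 5-exo-trig to the enoate through a chair-like transition state with the aryl group pseudo-equatorial (aryl trans to CH2OTi, the two new ring substituents cis), a second Cp2TiCl reduces the α-ester radical to a titanium enolate, I2 iodinates it to 7, and the neighbouring titanium alkoxide displaces iodide (5-exo-tet, Williamson type) to close ring B with cis fusion, the C1 centre being left as an epimer mixture that does not matter; the closest known reaction type is the trivalent titanium epoxide radical cyclisation of epoxy cinnamyl ethers finished with iodine to close the second tetrahydrofuran ring, shown for benzylic but not for α-ester termini.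

**Step 6**
Reactants: 8 ethyl (3aR,4S,6aR)-4-[3-methoxy-4-(triisopropylsilyloxy)phenyl]tetrahydro-1H,3H-furo[3,4-c]furan-1-carboxylate
Product: 9 (3aR,4S,6aR)-4-[3-methoxy-4-(triisopropylsilyloxy)phenyl]tetrahydro-1H,3H-furo[3,4-c]furan-1-carboxylic acid (C1 epimers)
Conditions: LiOH, THF/H2O, 0 °C; then dilute HCl to pH 3
Reagents that add atoms: lithium hydroxide, [Li+].[OH-]
Why: Saponification of the activated α-alkoxy ester should be fast at 0 °C, which spares the hindered aryl silyl ether; the C1 epimer composition is irrelevant for step 8.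

**Step 7**
Reactants: 10 4-bromo-2-methoxyphenol, 11 1-bromo-3-methylbut-2-ene (prenyl bromide)
Product: 12 4-bromo-2-methoxy-1-(3-methylbut-2-enyloxy)benzene
Conditions: K2CO3, acetone, 50 °C
Reagents that add atoms: none
Why: Williamson etherification of the phenoxide with a primary allylic bromide (SN2, O-alkylation).

**Step 8**
Reactants: 9 (3aR,4S,6aR)-4-[3-methoxy-4-(triisopropylsilyloxy)phenyl]tetrahydro-1H,3H-furo[3,4-c]furan-1-carboxylic acid, 12 4-bromo-2-methoxy-1-(3-methylbut-2-enyloxy)benzene
Product: 13 (1S,3aR,4S,6aR)-1-[3-methoxy-4-(3-methylbut-2-enyloxy)phenyl]-4-[3-methoxy-4-(triisopropylsilyloxy)phenyl]tetrahydro-1H,3H-furo[3,4-c]furan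
Conditions: Ir[dF(CF3)ppy]2(dtbbpy)PF6 (1 mol %), NiCl2(dme) (10 mol %), dtbbpy (15 mol %), Cs2CO3, DMF, blue LEDs, 25 °C
Reagents that add atoms: none
Why: Excited Ir[dF(CF3)ppy]2(dtbbpy)PF6 oxidises the caesium carboxylate of 9, CO2 is lost and both C1 epimers converge on one C1 radical stabilised by O2, while zerovalent nickel inserts into the C–Br bond of 12, captures the radical, and the trivalent nickel aryl alkyl species reductively eliminates to form the C1–aryl bond. The closest known reaction type is the photoredox/nickel decarboxylative arylation of tetrahydrofuran-2-carboxylic and furanosyl acids with aryl bromides. No ring is closed. The new C1 stereocentre is set by the substrate: C1 sits next to ring-fusion carbon C6a of the cis-fused dioxabicyclo[3.3.0]octane, nickel should approach the convex face trans to the C6a–C6 bond, and reductive elimination retains that geometry, which places the aryl group exo (1S), as at C4. The step needs facial selectivity and chemoselectivity over the prenyl alkene and the benzylic C4–H; the V shape of the bicycle should secure the first and the fast capture of the nucleophilic α-oxy radical by nickel the second.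

**Step 9**
Reactants: 13 (1S,3aR,4S,6aR)-1-[3-methoxy-4-(3-methylbut-2-enyloxy)phenyl]-4-[3-methoxy-4-(triisopropylsilyloxy)phenyl]tetrahydro-1H,3H-furo[3,4-c]furan
Product: 14 (1S,3aR,4S,6aR)-4-(4-hydroxy-3-methoxyphenyl)-1-[3-methoxy-4-(3-methylbut-2-enyloxy)phenyl]tetrahydro-1H,3H-furo[3,4-c]furan (target)
Conditions: Bu4NF, AcOH, THF, 0 °C
Reagents that add atoms: none
Why: Fluoride-driven cleavage of the aryl Si–O bond, buffered with AcOH so that the phenoxide para to the C4 benzylic ether does not open ring A; the prenyl ether and both benzylic ethers should be inert.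

**Compound list**
1 | vanillin (4-hydroxy-3-methoxybenzaldehyde) | COc1cc(C=O)ccc1O | starting material
2 | 3-methoxy-4-(triisopropylsilyloxy)benzaldehyde | COc1cc(C=O)ccc1O[Si](C(C)C)(C(C)C)C(C)C | intermediate
3 | rac-1-[3-methoxy-4-(triisopropylsilyloxy)phenyl]prop-2-en-1-ol | COc1cc(C(O)C=C)ccc1O[Si](C(C)C)(C(C)C)C(C)C | intermediate
4 | ethyl (E)-4-hydroxybut-2-enoate | CCOC(=O)/C=C/CO | starting material
5 | ethyl (E)-4-{[(1S)-1-[3-methoxy-4-(triisopropylsilyloxy)phenyl]prop-2-en-1-yl]oxy}but-2-enoate | COc1cc([C@H](C=C)OC/C=C/C(=O)OCC)ccc1O[Si](C(C)C)(C(C)C)C(C)C | intermediate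
6 | ethyl (E)-4-{(R)-[3-methoxy-4-(triisopropylsilyloxy)phenyl](oxiran-2-yl)methoxy}but-2-enoate, both oxirane epimers | COc1cc([C@H](C2CO2)OC/C=C/C(=O)OCC)ccc1O[Si](C(C)C)(C(C)C)C(C)C | intermediate
7 | ethyl 2-iodo-2-{(3R,4R,5S)-4-(hydroxymethyl)-5-[3-methoxy-4-(triisopropylsilyloxy)phenyl]oxolan-3-yl}acetate, present as its titanium alkoxide, either configuration at the CHI carbon | COc1cc([C@H]2OC[C@H](C(I)C(=O)OCC)[C@@H]2CO)ccc1O[Si](C(C)C)(C(C)C)C(C)C | intermediate
8 | ethyl (3aR,4S,6aR)-4-[3-methoxy-4-(triisopropylsilyloxy)phenyl]tetrahydro-1H,3H-furo[3,4-c]furan-1-carboxylate, C1 epimers | COc1cc([C@H]2OC[C@H]3[C@@H]2COC3C(=O)OCC)ccc1O[Si](C(C)C)(C(C)C)C(C)C | intermediate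
9 | (3aR,4S,6aR)-4-[3-methoxy-4-(triisopropylsilyloxy)phenyl]tetrahydro-1H,3H-furo[3,4-c]furan-1-carboxylic acid, C1 epimers | COc1cc([C@H]2OC[C@H]3[C@@H]2COC3C(=O)O)ccc1O[Si](C(C)C)(C(C)C)C(C)C | intermediate
10 | 4-bromo-2-methoxyphenol | COc1cc(Br)ccc1O | starting material
11 | 1-bromo-3-methylbut-2-ene | CC(C)=CCBr | starting material
12 | 4-bromo-2-methoxy-1-(3-methylbut-2-enyloxy)benzene | COc1cc(Br)ccc1OCC=C(C)C | intermediate
13 | (1S,3aR,4S,6aR)-1-[3-methoxy-4-(3-methylbut-2-enyloxy)phenyl]-4-[3-methoxy-4-(triisopropylsilyloxy)phenyl]tetrahydro-1H,3H-furo[3,4-c]furan | COc1cc([C@H]2OC[C@H]3[C@@H]2CO[C@@H]3c2ccc(OCC=C(C)C)c(OC)c2)ccc1O[Si](C(C)C)(C(C)C)C(C)C | intermediate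
14 | (1S,3aR,4S,6aR)-4-(4-hydroxy-3-methoxyphenyl)-1-[3-methoxy-4-(3-methylbut-2-enyloxy)phenyl]tetrahydro-1H,3H-furo[3,4-c]furan | COc1cc([C@H]2OC[C@H]3[C@@H]2CO[C@@H]3c2ccc(OCC=C(C)C)c(OC)c2)ccc1O | target

Total step count: 9. Longest linear sequence: 8 steps (steps 1 to 6, 8 and 9); step 7 makes the coupling partner.

**Steps most likely to fail**

Step 5 (proposed new method). The titanium enolate may be protonated or may lactonise before iodine reaches it, or the α-iodo ester may lose HI instead of closing ring B. Fallback from 6, by known reactions: the same Cp2TiCl cyclisation is run without iodine and quenched with aqueous acid, so that the cis hydroxy ester lactonises to the bicyclic δ-lactone F1. Enolisation (LiN(SiMe3)2, Me3SiCl, −78 °C) followed by NBS should give the α-bromo lactone F2. K2CO3 in EtOH then opens the lactone, and the freed alkoxide displaces bromide (the ring contraction of α-halo δ-lactones to tetrahydrofuran-2-carboxylates), which comes back to the route at 8.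

Step 8. Oxidative addition of the electron-rich aryl bromide may be slow enough that the C1 radical is simply reduced; facial discrimination at nickel may be incomplete; the carbonate base may strip the silyl group and let the phenoxide quench the photocatalyst. Fallback from 9, ionic instead of radical: oxidative decarboxylation with Pb(OAc)4 (pyridine, benzene) should give the C1 acetate F3, and PhSO2H with CaCl2 in CH2Cl2 the C1 phenyl sulfone F4. The aryl Grignard reagent F5 (from 12 and Mg), combined with ZnBr2 in THF, then displaces sulfinate through the ring B oxocarbenium ion, attacked on the convex face, and comes back to the route at 13.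

Step 3. The very electron-rich carbinol may ionise under acid outside the chiral catalyst, giving racemic or linear (cinnamyl) ether, or may undergo allylic transposition. Fallback from 3: Sharpless kinetic resolution (Ti(OiPr)4, the diisopropyl tartrate enantiomer that consumes (R)-3, tBuOOH, 4 Å sieves, −20 °C) leaves the (S)-alcohol F6 and turns the other enantiomer into the anti epoxy alcohol F7, which is discarded. F6 is then O-alkylated with ethyl (E)-4-bromobut-2-enoate and Ag2O (CH2Cl2, dark), which comes back to the route at 5.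

**Further compounds**
F1 | step 5 | cis-fused δ-lactone of the cyclised hydroxy ester (lactone between the 4-CH2OH and the 3-CH2CO2 arm of the oxolane, aryl trans to the lactone CH2O) | COc1cc([C@H]2OC[C@H](CC(=O)OC3)[C@@H]23)ccc1O[Si](C(C)C)(C(C)C)C(C)C
F2 | step 5 | α-bromo derivative of F1 (bromine on the carbon next to the lactone carbonyl, either epimer) | COc1cc([C@H]2OC[C@H](C(Br)C(=O)OC3)[C@@H]23)ccc1O[Si](C(C)C)(C(C)C)C(C)C
F3 | step 8 | (3aR,4S,6aR)-4-[3-methoxy-4-(triisopropylsilyloxy)phenyl]tetrahydro-1H,3H-furo[3,4-c]furan-1-yl acetate, C1 epimers | COc1cc([C@H]2OC[C@H]3[C@@H]2COC3OC(C)=O)ccc1O[Si](C(C)C)(C(C)C)C(C)C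
F4 | step 8 | (3aR,4S,6aR)-4-[3-methoxy-4-(triisopropylsilyloxy)phenyl]-1-(phenylsulfonyl)tetrahydro-1H,3H-furo[3,4-c]furan, C1 epimers | COc1cc([C@H]2OC[C@H]3[C@@H]2COC3S(=O)(=O)c2ccccc2)ccc1O[Si](C(C)C)(C(C)C)C(C)C
F5 | step 8 | [3-methoxy-4-(3-methylbut-2-enyloxy)phenyl]magnesium bromide | COc1cc([Mg]Br)ccc1OCC=C(C)C
F6 | step 3 | (S)-1-[3-methoxy-4-(triisopropylsilyloxy)phenyl]prop-2-en-1-ol | COc1cc([C@H](C=C)O)ccc1O[Si](C(C)C)(C(C)C)C(C)C
F7 | step 3 | (S)-[3-methoxy-4-(triisopropylsilyloxy)phenyl][(R)-oxiran-2-yl]methanol | COc1cc([C@@H]([C@H]2CO2)O)ccc1O[Si](C(C)C)(C(C)C)C(C)C
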